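**Retrosynthetic overview**

1. The target comes from an adduct heptaacetate by methanolysis of seven aryl acetates; its only free phenol is the one ortho to the ketone on ring D (the benzoyl ring).
2. Cyclohexene ring E is cut by an intermolecular, exo- and enantioselective [4+2] cycloaddition at C1–C2 and C5–C6 (C1 aroyl-bearing, C2 ring-A-bearing, C6 ring-B-bearing, C5 the CH2). This gives a 2'-hydroxychalcone triacetate (dienophile) and an (E)-1-aryl-3-methylbuta-1,3-diene that already holds the stilbene (rings A and C).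
3. Enabling feature: in ring E the C3=C4 bond (C4 carries the methyl) lies 3,4 to the aroyl-bearing C1, with the ring-A aryl on C2, a matched "ortho/para" Diels–Alder retron. The aroyl group on C1 is a 2-hydroxyaryl ketone whose phenol O and carbonyl O close a six-membered chelate on a chiral VANOL borate.
4. The dienophile comes from a Claisen–Schmidt condensation of MOM-protected 2,4-dihydroxyacetophenone and 2,4-dihydroxybenzaldehyde, then MOM-to-acetate exchange. The diene comes from a Suzuki–Miyaura coupling of a bromostilbene tetraacetate (Horner–Wadsworth–Emmons olefination, demethylation, acetylation) with an (E)-dienylboronate.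
5. Ring order: benzene rings A–D are purchased; ring E is the only ring built and is closed last.

Key step: step 11

Assumption: (R)-VANOL is written as the ligand whose borate exposes the Cα-Re/Cβ-Re face of the chelated chalcone. This facial sense rests on analogy with related chelates; if it proved opposite, (S)-VANOL would be used in the same step with no other change.

**Route**

Step 1
Reactants: 1 2,4-dihydroxyacetophenone
Product: 2 1-[2-hydroxy-4-(methoxymethoxy)phenyl]ethan-1-one
Conditions: MOMCl (1.1 equiv), K2CO3, acetone, 0 °C to rt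
Reagents that add atoms: chloromethyl methyl ether, COCCl
Why: Williamson-type O-alkylation; the 2-OH is hydrogen-bonded to the ketone and far less nucleophilic, so only the 4-OH should be etherified.

Step 2
Reactants: 3 2,4-dihydroxybenzaldehyde
Product: 4 2,4-bis(methoxymethoxy)benzaldehyde
Conditions: NaH (2.4 equiv), MOMCl (2.4 equiv), DMF, 0 °C to rt
Reagents that add atoms: chloromethyl methyl ether, COCCl
Why: Williamson O-alkylation of the bis-phenoxide; full deprotonation overrides the hydrogen bond of the 2-OH, so both phenols are masked for the base-mediated condensation.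

Step 3
Reactants: 2 1-[2-hydroxy-4-(methoxymethoxy)phenyl]ethan-1-one; 4 2,4-bis(methoxymethoxy)benzaldehyde
Product: 5 (E)-1-[2-hydroxy-4-(methoxymethoxy)phenyl]-3-[2,4-bis(methoxymethoxy)phenyl]prop-2-en-1-one
Conditions: KOH, EtOH/H2O, rt; then dilute AcOH to pH 6
Reagents that add atoms: none
Why: Claisen–Schmidt (crossed aldol) condensation; the non-enolisable aldehyde traps the ketone enolate and E1cB dehydration gives the conjugated E-enone, the thermodynamic geometry, with MOM ethers stable to base.

Step 4
Reactants: 5 (E)-1-[2-hydroxy-4-(methoxymethoxy)phenyl]-3-[2,4-bis(methoxymethoxy)phenyl]prop-2-en-1-one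
Product: 6 (E)-1,3-bis(2,4-dihydroxyphenyl)prop-2-en-1-one
Conditions: 3 M HCl (aq), MeOH, 50 °C, dark
Reagents that add atoms: none
Why: Acid-catalysed acetal exchange removes the three MOM groups as dimethoxymethane; the E-geometry holds the ring-B 2-OH away from the carbonyl, so the chalcone should survive brief warming.

Step 5
Reactants: 6 (E)-1,3-bis(2,4-dihydroxyphenyl)prop-2-en-1-one
Product: 7 (E)-1-(4-acetoxy-2-hydroxyphenyl)-3-(2,4-diacetoxyphenyl)prop-2-en-1-one
Conditions: Ac2O (3.05 equiv), pyridine, CH2Cl2, 0 °C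
Reagents that add atoms: acetic anhydride, CC(=O)OC(C)=O
Why: Chemoselective O-acylation; the 2'-OH is chelated to the carbonyl and least nucleophilic, so three equivalents of anhydride should acetylate only the other three phenols and leave the hydroxyl that step 11 needs.

Step 6
Reactants: 8 5-bromo-2,4-dimethoxybenzaldehyde; 9 diethyl (3,5-dimethoxybenzyl)phosphonate
Product: 10 1-bromo-5-[(E)-2-(3,5-dimethoxyphenyl)ethenyl]-2,4-dimethoxybenzene
Conditions: KOtBu, THF, 0 °C to rt
Reagents that add atoms: none
Why: Horner–Wadsworth–Emmons olefination of a benzylic phosphonate with an aryl aldehyde, which should give the E-stilbene under thermodynamic control of the elimination; the aryl bromide is inert.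

Step 7
Reactants: 10 1-bromo-5-[(E)-2-(3,5-dimethoxyphenyl)ethenyl]-2,4-dimethoxybenzene
Product: 11 4-bromo-6-[(E)-2-(3,5-dihydroxyphenyl)ethenyl]benzene-1,3-diol
Conditions: BBr3 (8 equiv), CH2Cl2, −78 °C to 0 °C; then ice/H2O
Reagents that add atoms: none
Why: Lewis-acid cleavage of aryl methyl ethers (BBr3 demethylation) frees all four phenols before any acid-labile diene is present; the aryl bromide and E-alkene are retained.

Step 8
Reactants: 11 4-bromo-6-[(E)-2-(3,5-dihydroxyphenyl)ethenyl]benzene-1,3-diol
Product: 12 4-bromo-6-[(E)-2-(3,5-diacetoxyphenyl)ethenyl]-1,3-phenylene diacetate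
Conditions: Ac2O (excess), pyridine, DMAP (cat.), CH2Cl2, rt
Reagents that add atoms: acetic anhydride, CC(=O)OC(C)=O
Why: Exhaustive O-acetylation with nucleophilic catalysis installs the base-removable group used in the endgame and makes the aryl bromide less electron-rich for oxidative addition.

Step 9
Reactants: 13 2-methylbut-1-en-3-yne
Product: 14 4,4,5,5-tetramethyl-2-[(1E)-3-methylbuta-1,3-dien-1-yl]-1,3,2-dioxaborolane
Conditions: pinacolborane (1.05 equiv), Cp2Zr(H)Cl (5 mol %), Et3N (10 mol %), neat, sealed tube, 25 to 40 °C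
Reagents that add atoms: pinacolborane, CC1(C)OBOC1(C)C
Why: Cp2Zr(H)Cl-catalysed hydroboration of the terminal alkyne (syn, anti-Markovnikov) is faster than that of the 1,1-disubstituted alkene and should give the E-dienylboronate directly.

Step 10
Reactants: 12 4-bromo-6-[(E)-2-(3,5-diacetoxyphenyl)ethenyl]-1,3-phenylene diacetate; 14 4,4,5,5-tetramethyl-2-[(1E)-3-methylbuta-1,3-dien-1-yl]-1,3,2-dioxaborolane
Product: 15 4-[(E)-2-(3,5-diacetoxyphenyl)ethenyl]-6-[(1E)-3-methylbuta-1,3-dien-1-yl]-1,3-phenylene diacetate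
Conditions: Pd(dppf)Cl2 (5 mol %), CsF (3 equiv), BHT (cat.), dry degassed 1,4-dioxane, 80 °C
Reagents that add atoms: none
Why: Suzuki–Miyaura coupling under anhydrous fluoride activation (oxidative addition of zerovalent palladium into C–Br, transmetalation, reductive elimination) retains the E-alkenyl geometry and avoids aqueous base, so the four aryl acetates should survive.

Step 11
Reactants: 7 (E)-1-(4-acetoxy-2-hydroxyphenyl)-3-(2,4-diacetoxyphenyl)prop-2-en-1-one; 15 4-[(E)-2-(3,5-diacetoxyphenyl)ethenyl]-6-[(1E)-3-methylbuta-1,3-dien-1-yl]-1,3-phenylene diacetate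
Product: 18 exo-(1S,2S,6R) cycloadduct heptaacetate (2'-OH free), via chalcone VANOL-borate chelate 16 (not isolated), via cycloadduct VANOL-borate chelate 17 (not isolated)
Conditions: (R)-VANOL (1.3 equiv), BH3·THF (1.2 equiv), AcOH (1.2 equiv), THF, rt, then evaporation; 7 (1.0 equiv), then 15 (1.5 equiv), PhCF3, rt to 40 °C; MeOH/H2O work-up, ligand recovered
Reagents that add atoms: none
Why: The in situ VANOL acetoxyborate exchanges acetate for the only free phenol of 7 to give the tetracoordinate spiro-borate 16, whose six-membered O–B–O chelate locks the enone s-cis and lowers its LUMO; the electron-rich diene 15 then adds in a concerted, asynchronous [4+2] cycloaddition (the diene CH2 to β-carbon bond leading) to give chelate 17, which aqueous work-up hydrolyses to 18 with release of the ligand. The closest known reaction type is the chiral diol–boron-promoted asymmetric Diels–Alder reaction of 2'-hydroxychalcones with 1-aryl-3-methylbuta-1,3-dienes. Ring E is closed by intermolecular [4+2] annulation, suprafacial on both components, which forms the C1–C2 and C5–C6 bonds at once. The C1/C6 trans relation is copied from the E-enone, the C2 configuration relative to C1 follows from the E-diene reacting through the transition state with the boron-bound aroyl group exo (ring B endo), and the absolute configuration of all three centres is set by the ligand, one 3-phenylnaphthyl wall of which should cover one enone face so that the diene adds to the Cα-Re/Cβ-Re face. Regioselectivity is secured because the 1-aryl and 3-methyl groups of 15 both place the largest HOMO coefficient on the CH2 terminus, which pairs with the β-carbon of 16. The demanding requirement is exo selectivity, which is expected from the bulk of the spiro-borate around the carbonyl (it disfavours placing the tetrasubstituted ring A of the diene beneath it) and from π-stacking of the endo ring B with the diene, while acetylation of every other phenol ensures that boron binds only at the ketone chelate site.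

Step 12
Reactants: 18 exo-(1S,2S,6R) cycloadduct heptaacetate (2'-OH free)
Product: 19 (2,4-dihydroxyphenyl)[(1S,2S,6R)-6-(2,4-dihydroxyphenyl)-2-{5-[(E)-2-(3,5-dihydroxyphenyl)ethenyl]-2,4-dihydroxyphenyl}-4-methylcyclohex-3-en-1-yl]methanone
Conditions: K2CO3, degassed MeOH, 0 °C to rt, argon; then dilute AcOH to pH 6
Reagents that add atoms: none
Why: Base-catalysed transesterification (methanolysis) of the seven aryl acetates under acid-free conditions avoids ketalisation of the ketone by the flanking ortho-phenols, and because the all-trans (all-equatorial) arrangement is the thermodynamic one the enolisable C1 centre should not drift.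

**Compound list**

1 | 2,4-dihydroxyacetophenone | CC(=O)c1ccc(O)cc1O | starting material
2 | 1-[2-hydroxy-4-(methoxymethoxy)phenyl]ethan-1-one | CC(=O)c1ccc(OCOC)cc1O | intermediate
3 | 2,4-dihydroxybenzaldehyde | O=Cc1ccc(O)cc1O | starting material
4 | 2,4-bis(methoxymethoxy)benzaldehyde | COCOc1ccc(C=O)c(OCOC)c1 | intermediate
5 | (E)-1-[2-hydroxy-4-(methoxymethoxy)phenyl]-3-[2,4-bis(methoxymethoxy)phenyl]prop-2-en-1-one | COCOc1ccc(C(=O)/C=C/c2ccc(OCOC)cc2OCOC)c(O)c1 | intermediate
6 | (E)-1,3-bis(2,4-dihydroxyphenyl)prop-2-en-1-one | O=C(/C=C/c1ccc(O)cc1O)c1ccc(O)cc1O | intermediate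
7 | (E)-1-(4-acetoxy-2-hydroxyphenyl)-3-(2,4-diacetoxyphenyl)prop-2-en-1-one | CC(=O)Oc1ccc(C(=O)/C=C/c2ccc(OC(C)=O)cc2OC(C)=O)c(O)c1 | intermediate
8 | 5-bromo-2,4-dimethoxybenzaldehyde | COc1cc(OC)c(C=O)cc1Br | starting material
9 | diethyl (3,5-dimethoxybenzyl)phosphonate | CCOP(=O)(Cc1cc(OC)cc(OC)c1)OCC | starting material
10 | 1-bromo-5-[(E)-2-(3,5-dimethoxyphenyl)ethenyl]-2,4-dimethoxybenzene | COc1cc(OC)cc(/C=C/c2cc(Br)c(OC)cc2OC)c1 | intermediate
11 | 4-bromo-6-[(E)-2-(3,5-dihydroxyphenyl)ethenyl]benzene-1,3-diol | Oc1cc(O)cc(/C=C/c2cc(Br)c(O)cc2O)c1 | intermediate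
12 | 4-bromo-6-[(E)-2-(3,5-diacetoxyphenyl)ethenyl]-1,3-phenylene diacetate | CC(=O)Oc1cc(OC(C)=O)cc(/C=C/c2cc(Br)c(OC(C)=O)cc2OC(C)=O)c1 | intermediate
13 | 2-methylbut-1-en-3-yne | C=C(C)C#C | starting material
14 | 4,4,5,5-tetramethyl-2-[(1E)-3-methylbuta-1,3-dien-1-yl]-1,3,2-dioxaborolane | C=C(C)/C=C/B1OC(C)(C)C(C)(C)O1 | intermediate
15 | 4-[(E)-2-(3,5-diacetoxyphenyl)ethenyl]-6-[(1E)-3-methylbuta-1,3-dien-1-yl]-1,3-phenylene diacetate | C=C(C)/C=C/c1cc(/C=C/c2cc(OC(C)=O)cc(OC(C)=O)c2)c(OC(C)=O)cc1OC(C)=O | intermediate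
16 | spiro-borate chelate of 7: boron bound to the 2'-phenolate O, the ketone O and both oxygens of (R)-VANOL (axial chirality of the ligand not encoded in the SMILES) | CC(=O)Oc1ccc2c(c1)O[B-]1(Oc3c(-c4c(O1)c5ccccc5cc4-c4ccccc4)c(-c4ccccc4)cc4ccccc34)[O+]=C2/C=C/c1ccc(OC(C)=O)cc1OC(C)=O | intermediate
17 | the same (R)-VANOL spiro-borate chelate on the (1S,2S,6R) cycloadduct (axial chirality of the ligand not encoded) | CC1=C[C@H](c2cc(/C=C/c3cc(OC(C)=O)cc(OC(C)=O)c3)c(OC(C)=O)cc2OC(C)=O)[C@@H](C2=[O+][B-]3(Oc4cc(OC(C)=O)ccc42)Oc2c(-c4c(O3)c5ccccc5cc4-c4ccccc4)c(-c4ccccc4)cc4ccccc24)[C@H](c2ccc(OC(C)=O)cc2OC(C)=O)C1 | intermediate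
18 | (4-acetoxy-2-hydroxyphenyl)[(1S,2S,6R)-6-(2,4-diacetoxyphenyl)-2-{2,4-diacetoxy-5-[(E)-2-(3,5-diacetoxyphenyl)ethenyl]phenyl}-4-methylcyclohex-3-en-1-yl]methanone | CC1=C[C@H](c2cc(/C=C/c3cc(OC(C)=O)cc(OC(C)=O)c3)c(OC(C)=O)cc2OC(C)=O)[C@@H](C(=O)c2ccc(OC(C)=O)cc2O)[C@H](c2ccc(OC(C)=O)cc2OC(C)=O)C1 | intermediate
19 | (2,4-dihydroxyphenyl)[(1S,2S,6R)-6-(2,4-dihydroxyphenyl)-2-{5-[(E)-2-(3,5-dihydroxyphenyl)ethenyl]-2,4-dihydroxyphenyl}-4-methylcyclohex-3-en-1-yl]methanone | CC1=C[C@H](c2cc(/C=C/c3cc(O)cc(O)c3)c(O)cc2O)[C@@H](C(=O)c2ccc(O)cc2O)[C@H](c2ccc(O)cc2O)C1 | target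

**Step count**

Total steps: 12. Longest linear sequence: 6 steps (1 → 2 → 5 → 6 → 7 → 18 → 19; equally 8 → 10 → 11 → 12 → 15 → 18 → 19).

**Steps most likely to fail, with fallbacks**

1. Step 11. The borate chelate may discriminate too weakly between exo and endo approach or between the two enone faces, or the diene may oligomerise under the Lewis acid. Fallback: setting out from 7 and 15, the cycloaddition would be run thermally without boron (toluene, BHT, sealed tube, 120 °C), which should give both diastereomers as racemates. The exo diastereomer, the racemic exo adduct F1, would be separated on silica and resolved by preparative HPLC on a cellulose tris(3,5-dimethylphenylcarbamate) stationary phase; the (1S,2S,6R) enantiomer is 18, where the route is rejoined.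

2. Step 10. Aryl acetates may be lost to fluoride, and the dienylboronate may protodeboronate or polymerise before transmetalation. Fallback: setting out from 12, a Heck reaction with 2-methylbut-3-en-2-ol (Pd(OAc)2, P(o-tol)3, Et3N, DMF, 90 °C) would give the E-configured tertiary allylic alcohol F2. Dehydration (MsCl, excess Et3N, CH2Cl2, 0 °C to rt), in which only methyl hydrogens can be lost, would give 15, where the route is rejoined.

3. Step 7. The electron-rich stilbene may oligomerise under acid (protonation of the alkene conjugated to the resorcinol ring), or ether cleavage may stay incomplete. Fallback: setting out from 8, BBr3 demethylation at the aldehyde stage, where no stilbene is present, would give 5-bromo-2,4-dihydroxybenzaldehyde F3. Acetylation (Ac2O, pyridine) would give 5-bromo-2,4-diacetoxybenzaldehyde F4. A Heck coupling with commercial 3,5-diacetoxystyrene (Pd(OAc)2, P(o-tol)3, Et3N, DMF, 90 °C) would give the stilbene aldehyde tetraacetate F5; since ring A is a 4,6-disubstituted resorcinol, the former aldehyde and bromide positions are interchangeable. Zinc-mediated Barbier addition of 3-bromo-2-methylpropene (Zn dust, THF/aq NH4Cl, rt) would give the racemic homoallylic alcohol F6. Dehydration into conjugation (MsCl, excess Et3N, CH2Cl2, 0 to 40 °C) would give 15, where the route is rejoined; steps 6 to 10 are then not needed.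

**Further compounds**

F1 | step 11 | racemic exo adduct (18 together with its enantiomer) | CC1=C[C@H](c2cc(/C=C/c3cc(OC(C)=O)cc(OC(C)=O)c3)c(OC(C)=O)cc2OC(C)=O)[C@@H](C(=O)c2ccc(OC(C)=O)cc2O)[C@H](c2ccc(OC(C)=O)cc2OC(C)=O)C1.CC1=C[C@@H](c2cc(/C=C/c3cc(OC(C)=O)cc(OC(C)=O)c3)c(OC(C)=O)cc2OC(C)=O)[C@H](C(=O)c2ccc(OC(C)=O)cc2O)[C@@H](c2ccc(OC(C)=O)cc2OC(C)=O)C1
F2 | step 10 | 4-[(E)-2-(3,5-diacetoxyphenyl)ethenyl]-6-[(1E)-3-hydroxy-3-methylbut-1-en-1-yl]-1,3-phenylene diacetate | CC(C)(O)/C=C/c1cc(/C=C/c2cc(OC(C)=O)cc(OC(C)=O)c2)c(OC(C)=O)cc1OC(C)=O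
F3 | step 7 | 5-bromo-2,4-dihydroxybenzaldehyde | O=Cc1cc(Br)c(O)cc1O
F4 | step 7 | 5-bromo-2,4-diacetoxybenzaldehyde | CC(=O)Oc1cc(OC(C)=O)c(C=O)cc1Br
F5 | step 7 | 4-[(E)-2-(3,5-diacetoxyphenyl)ethenyl]-6-formyl-1,3-phenylene diacetate | CC(=O)Oc1cc(OC(C)=O)cc(/C=C/c2cc(C=O)c(OC(C)=O)cc2OC(C)=O)c1
F6 | step 7 | 4-[(E)-2-(3,5-diacetoxyphenyl)ethenyl]-6-(1-hydroxy-3-methylbut-3-en-1-yl)-1,3-phenylene diacetate (racemic) | C=C(C)CC(O)c1cc(/C=C/c2cc(OC(C)=O)cc(OC(C)=O)c2)c(OC(C)=O)cc1OC(C)=O
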